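We will read these flasks on the catalyst clock instead of the minute hand: catalyst concentration multiplied by elapsed time, which comes to 1.80 M·s for the grey run at 25 min. The blue run justifies the choice. It holds 1.50 times the catalyst of the amber run, and at one clock reading of 0.360 M·s, blue at 10 min and amber at 15 min both show 111 mM of product.

| flask | substrate | partner | catalyst | time |
|---|---|---|---|---|
| amber | 200 mM | 400 mM | 0.400 mM |  |
| green | 80.0 mM | 280 mM | 0.400 mM |  |
| red | 600 mM | 400 mM | 0.400 mM |  |
| blue | 200 mM | 400 mM | 0.600 mM |  |
| grey | 400 mM | 400 mM | 1.20 mM | 25 min |

- amber run (time / min: [product] / mM): 1.1: 21; 3.4: 48; 6.4: 71; 10: 93; 15: 111; 20: 127; 25: 135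
- green run (time / min: [product] / mM): 1.1: 12; 3.4: 27; 6.4: 38; 10: 41; 15: 60; 20: 65; 25: 70
- red run (time / min: [product] / mM): 1.1: 22; 3.4: 69; 6.4: 111; 10: 139; 15: 187; 20: 203; 25: 230
- blue run (time / min: [product] / mM): 1.1: 25; 3.4: 64; 6.4: 89; 10: 111; 15: 127; 20: 146; 25: 157

(each reading ± 3 mM)

- the exponent of [partner] in the starting rate at the charge of the amber run (at the point where two percent of the substrate have become product)
- the exponent of [substrate] in the starting rate at the charge of the amber run (at the point where two percent of the substrate have become product) (one fixed amount of product, the same in the runs compared)
- the green run starts with 120 mM less of substrate and of partner than the amber run, and with no product. Compared where both hold the same amount of substrate, once fifteen percent of what the green run was charged with has turned into product, is the green run faster, slower or alike (within a tenth)?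
- product in the grey run at 25 min, as a share of the substrate charged

- Overall: substrate + partner -> product, with catalyst as catalyst.
- Constant volume, constant temperature.
- The analysis sees a species whether free or bound.
- An order is taken over about fifteen percent of the charge, up and down.

Now take the run slowly. In the first minutes, red has 3.00 times amber's substrate, yet at 3.4 min it has made 69 mM against amber's 48 mM. Read as a power of substrate, that gives an exponent near 0.330, a rough reading. No run varies partner apart from substrate, so we name no exponent for partner.

The middle is where to watch. Once amber has made 120 mM, it holds the substrate and partner that green was charged with. Yet green, over its first 3.4 min, runs at 7.94 mM min⁻¹, faster than the 2.40 mM min⁻¹ of amber around 20 min. We therefore expect green to be faster, and the difference between the two flasks at that point is the product amber carries.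

Late in amber, c(product) grows roughly as the square root of the clock: from 6.4 min to 25 min it rises 1.90 times, against a root of 1.98.

For grey, whose c(substrate) lies midway between amber's and red's, the mean of their last readings gives 182 mM at a clock of 0.600 M·s. The root rule carries that to 316 mM, or 79.0% of the charge. We read the root in amber up to 67.5% of its charge, so we treat the grey figure as our high side and commit to somewhat less.

The forecast gives 0.9 for partner, 0.2 for substrate, faster for green and 70% for grey, lower than our high side. On partner it warns that “partner was never varied independently”.

The flask gives 69.4% for grey, faster for green at a rate ratio of 4.1, 0.25 for substrate and 0.29 for partner.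

    catalyst + substrate ⇌ catalyst-substrate complex, settled at all times (1.220 M⁻¹)
    catalyst-substrate complex + partner ⇌ ternary complex, settled at all times (40.10 M⁻¹)
    ternary complex → product + catalyst (68.40 min⁻¹)
    catalyst + product ⇌ catalyst-product complex, settled at all times (73.90 M⁻¹)

The forecast parts from the flask on partner, 0.9 against 0.29. Grey's clock of 1.80 M·s equals 75.0 min at amber's catalyst. Amber reached product equal to half its substrate charge at 11.9 min, a clock of 0.286 M·s, and blue reached it at 7.94 min, a clock of 0.286 M·s.

(The numbers in the tables were generated by integration with made-up constants.)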